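**Retrosynthetic overview**
- Target ⇒ open the 4-pyranone at the aryl–O bond (O1–C8a) and remove C2: a 2-fluorodeoxybenzoin plus a formate ester that supplies C2 and O1.
- 2-Fluorodeoxybenzoin ⇒ chromene-6-carbaldehyde (as its aryldiazomethane) + 2-fluoro-4-methoxybenzaldehyde, joined by formal insertion into the formyl C–H bond.
- Chromene aldehyde ⇒ O-methylation of the 5-hydroxychromene aldehyde ⇒ pyran annulation (condensation, then oxa-6π closure of the C–O bond) of 2,4-dihydroxybenzaldehyde with 3-methylbut-2-enal.
- Ring order: the 2,2-dimethylpyran ring first (step 1), the 4-pyranone ring last (step 4); both benzene rings are bought.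

Assumption: the target has no stereocentre (it is achiral), so "single enantiomer" requires no stereocontrol.

**Route**

Step 1
Reactants: 1 2,4-dihydroxybenzaldehyde; 2 3-methylbut-2-enal
Product: 4 5-hydroxy-2,2-dimethyl-2H-chromene-6-carbaldehyde, via ortho-quinone methide 3 (not isolated)
Conditions: pyridine, 140 °C, sealed tube
Reagents that add atoms: none
Why: Base-mediated aldol-type condensation at C3 (the 2-OH is tied up in a hydrogen bond to the aldehyde, so the free 4-OH reacts and directs attack to the carbon between the two oxygens) gives the ortho-quinone methide, which closes the pyran C–O bond by oxa-6π electrocyclisation (formal [3+3] chromene annulation); no stereocentre is formed.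

Step 2
Reactants: 4 5-hydroxy-2,2-dimethyl-2H-chromene-6-carbaldehyde
Product: 5 5-methoxy-2,2-dimethyl-2H-chromene-6-carbaldehyde
Conditions: MeI, K2CO3, DMF, 50 °C
Reagents that add atoms: iodomethane, CI
Why: Williamson ether synthesis (SN2 O-methylation of the phenoxide); the aldehyde and the chromene alkene are inert to MeI/K2CO3.

Step 3
Reactants: 5 5-methoxy-2,2-dimethyl-2H-chromene-6-carbaldehyde; 6 4-methylbenzenesulfonohydrazide; 7 2-fluoro-4-methoxybenzaldehyde
Product: 10 1-(2-fluoro-4-methoxyphenyl)-2-(5-methoxy-2,2-dimethyl-2H-chromen-6-yl)ethan-1-one, via tosylhydrazone 8 (not isolated), via aryldiazomethane 9 (not isolated)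
Conditions: 6, MeOH, rt, then evaporate; 7 (1.5 equiv), Cs2CO3, 1,4-dioxane, 110 °C
Reagents that add atoms: none
Why: Bamford–Stevens generation of the electron-rich aryldiazomethane in the flask, addition of its carbon to the aldehyde carbonyl of 7 and 1,2-hydride shift with loss of N2 give the benzyl ketone (aldehyde-to-ketone homologation by formal formyl C–H insertion); base and heat leave the chromene, the aryl fluoride and the methyl ethers untouched.

Step 4
Reactants: 10 1-(2-fluoro-4-methoxyphenyl)-2-(5-methoxy-2,2-dimethyl-2H-chromen-6-yl)ethan-1-one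
Product: 12 7-methoxy-3-(5-methoxy-2,2-dimethyl-2H-chromen-6-yl)-4H-chromen-4-one, via sodium formyl enolate 11 (not isolated)
Conditions: NaH (1.1 equiv), HCO2Et (3 equiv), THF, 0 °C to rt; evaporate; DMSO, 120 °C
Reagents that add atoms: ethyl formate, CCOC=O
Why: Proposed new method: a formylative SNAr annulation in which the formate ester supplies both C2 and the ring oxygen O1. Claisen C-formylation of the ketone enolate gives the sodium hydroxymethylene enolate 11, whose formyl-derived oxygen is the only nucleophilic atom that can reach the ortho C–F carbon through a six-membered transition state. Attack gives a Meisenheimer complex stabilised by the ortho carbonyl, and loss of fluoride closes the 4-pyranone through the aryl C–O bond. Using close to one equivalent of base and stripping off ethanol before heating leaves almost no free alkoxide to compete for the C–F bond, and DMSO frees the enolate from its cation. The closest known reaction types are the Claisen formylation/cyclodehydration of 2-hydroxydeoxybenzoins to isoflavones and the base-mediated intramolecular SNAr O-arylation of 1-(2-fluoroaryl)-1,3-diketone enolates to flavones (Grohe-type ring closure of the quinolone series). To my knowledge it has not been shown for α-aryl-β-ketoaldehyde enolates on a fluoroarene that carries a para-methoxy donor. No stereocentre is formed.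

**Compound list**
1 | 2,4-dihydroxybenzaldehyde | O=Cc1ccc(O)cc1O | starting material
2 | 3-methylbut-2-enal | CC(C)=CC=O | starting material
3 | ortho-quinone methide: 2-hydroxy-3-(3-methylbut-2-en-1-ylidene)-4-oxocyclohexa-1,5-diene-1-carbaldehyde, Z exocyclic alkene (dienyl chain on the side of the ring C=O) | CC(C)=C/C=C1\C(=O)C=CC(C=O)=C1O | intermediate
4 | 5-hydroxy-2,2-dimethyl-2H-chromene-6-carbaldehyde | O=Cc1ccc2OC(C)(C)C=Cc2c1O | intermediate
5 | 5-methoxy-2,2-dimethyl-2H-chromene-6-carbaldehyde | O=Cc1ccc2OC(C)(C)C=Cc2c1OC | intermediate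
6 | 4-methylbenzenesulfonohydrazide | Cc1ccc(cc1)S(=O)(=O)NN | starting material
7 | 2-fluoro-4-methoxybenzaldehyde | COc1ccc(C=O)c(F)c1 | starting material
8 | N'-[(E)-(5-methoxy-2,2-dimethyl-2H-chromen-6-yl)methylidene]-4-methylbenzenesulfonohydrazide | Cc1ccc(cc1)S(=O)(=O)N/N=C/c1ccc2OC(C)(C)C=Cc2c1OC | intermediate
9 | 6-(diazomethyl)-5-methoxy-2,2-dimethyl-2H-chromene | [N-]=[N+]=Cc1ccc2OC(C)(C)C=Cc2c1OC | intermediate
10 | 1-(2-fluoro-4-methoxyphenyl)-2-(5-methoxy-2,2-dimethyl-2H-chromen-6-yl)ethan-1-one | COc1ccc(C(=O)Cc2ccc3OC(C)(C)C=Cc3c2OC)c(F)c1 | intermediate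
11 | sodium (Z)-3-(2-fluoro-4-methoxyphenyl)-2-(5-methoxy-2,2-dimethyl-2H-chromen-6-yl)-3-oxoprop-1-en-1-olate | [Na+].[O-]/C=C(/c1ccc2OC(C)(C)C=Cc2c1OC)C(=O)c1ccc(OC)cc1F | intermediate
12 | 7-methoxy-3-(5-methoxy-2,2-dimethyl-2H-chromen-6-yl)-4H-chromen-4-one | COc1ccc2c(=O)c(-c3ccc4c(c3OC)C=CC(C)(C)O4)coc2c1 | target

**Step count and risks**

Total steps: 4. Longest linear sequence: 4 (1 → 4 → 5 → 10 → 12).

The three steps most likely to fail:

Step 1 (moderate yield; the linear isomer or double annulation may contaminate the product). The fallback sets out from 1 and comes back at 4. The free 4-OH of 1 is alkylated with 3-chloro-3-methylbut-1-yne (K2CO3, KI, acetone, 60 °C) to give 2-hydroxy-4-[(2-methylbut-3-yn-2-yl)oxy]benzaldehyde F1. Heating F1 in N,N-diethylaniline at 190 °C brings about aryl propargyl ether Claisen rearrangement, 1,5-hydrogen shift and oxa-6π closure to 4, the chelated 2-OH again steering the rearrangement to C3.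

Step 3 (possible aryl instead of hydride migration, diazo decomposition, or displacement of the activated fluoride of 7 by the sulfinate). The fallback sets out from 5, using 7, and comes back at 10. Kabachnik–Fields condensation of 7 with aniline and diethyl phosphite gives diethyl [(2-fluoro-4-methoxyphenyl)(phenylamino)methyl]phosphonate F2. Horner–Wadsworth–Emmons olefination of 5 with the anion of F2 (NaH, THF) gives N-[1-(2-fluoro-4-methoxyphenyl)-2-(5-methoxy-2,2-dimethyl-2H-chromen-6-yl)ethenyl]aniline F3, and mild hydrolysis with dilute aqueous HCl in THF at rt gives 10.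

Step 4 (the proposed new step; the SNAr closure may be slow because the para-methoxy group and the enolate charge weaken the activation by the carbonyl, and residual ethoxide could displace fluoride). The fallback uses known chemistry, sets out from 5 and comes back at 12. Claisen–Schmidt condensation of 5 with 1-(2-hydroxy-4-methoxyphenyl)ethan-1-one (KOH, EtOH, rt) gives (E)-1-(2-hydroxy-4-methoxyphenyl)-3-(5-methoxy-2,2-dimethyl-2H-chromen-6-yl)prop-2-en-1-one F4. Oxidative 1,2-aryl migration with Tl(NO3)3·3H2O in MeOH/HC(OMe)3 at rt gives racemic 1-(2-hydroxy-4-methoxyphenyl)-3,3-dimethoxy-2-(5-methoxy-2,2-dimethyl-2H-chromen-6-yl)propan-1-one F5, and HCl in MeOH at 50 °C closes the pyranone to 12.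

**Further compounds**
F1 | step 1 | 2-hydroxy-4-[(2-methylbut-3-yn-2-yl)oxy]benzaldehyde | C#CC(C)(C)Oc1ccc(C=O)c(O)c1
F2 | step 3 | diethyl [(2-fluoro-4-methoxyphenyl)(phenylamino)methyl]phosphonate (racemic) | CCOP(=O)(OCC)C(Nc1ccccc1)c1ccc(OC)cc1F
F3 | step 3 | N-[1-(2-fluoro-4-methoxyphenyl)-2-(5-methoxy-2,2-dimethyl-2H-chromen-6-yl)ethenyl]aniline (E/Z mixture) | COc1ccc(C(Nc2ccccc2)=Cc2ccc3OC(C)(C)C=Cc3c2OC)c(F)c1
F4 | step 4 | (E)-1-(2-hydroxy-4-methoxyphenyl)-3-(5-methoxy-2,2-dimethyl-2H-chromen-6-yl)prop-2-en-1-one | COc1ccc(C(=O)/C=C/c2ccc3OC(C)(C)C=Cc3c2OC)c(O)c1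
F5 | step 4 | 1-(2-hydroxy-4-methoxyphenyl)-3,3-dimethoxy-2-(5-methoxy-2,2-dimethyl-2H-chromen-6-yl)propan-1-one (racemic) | COc1ccc(C(=O)C(C(OC)OC)c2ccc3OC(C)(C)C=Cc3c2OC)c(O)c1
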